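**Retrosynthetic overview**
1. Target (6) ⇒ global debenzylation of the heptabenzyl dimer 5.
2. 5 ⇒ the single new bond, C3(flavanone)–C8(dihydroflavonol). This is an SN2 C-alkylation of the chelated 5-phenoxide of the taxifolin tetrabenzyl ether 4 by the taxifolin-derived α-bromoketone 3.
3. Both halves come from (+)-taxifolin (2R,3R). All four rings and both sets of stereocenters are already present, so no ring is built. The flavanone C3 configuration is set by the SN2 inversion and confirmed by equilibration to the 2,3-trans isomer.

**Assumptions (one line each)**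
- The C6-regioisomer formed in step 4 is removed by chromatography.
- The 5-OH groups stay free through steps 1–4 because they are H-bonded to C4=O.
- The 2,3-trans arrangement is the thermodynamic one, so it is reached at C3 of unit 1 by enolisation.

**Step 1**
Reactants: 1, (+)-taxifolin, (2R,3R)-3,5,7,3',4'-pentahydroxyflavanone.
Product: 2, (2R,3R)-7,3',4'-tri-O-benzyltaxifolin (3-OH and 5-OH free).
Conditions: BnBr (3.3 equiv), K2CO3, acetone, 50 °C.
Reagents that add atoms: benzyl bromide, BrCc1ccccc1.
Why: Williamson etherification is selective for the acidic 7-, 3'- and 4'-phenols. The 5-OH is chelated to C4=O and the 3-OH is aliphatic, so neither reacts. No stereocenter is touched.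

**Step 2**
Reactants: 2.
Product: 3, (2R,3S)-3-bromo-7,3',4'-tri-O-benzyl-5-hydroxyflavanone (2,3-cis).
Conditions: CBr4, PPh3, CH2Cl2, 0 °C → rt.
Reagents that add atoms: carbon tetrabromide, BrC(Br)(Br)Br (supplies Br).
Why: Appel-type activation of the secondary α-ketol followed by bromide SN2 inverts C3 only; C2 is unchanged.

**Step 3**
Reactants: 2.
Product: 4, (2R,3R)-3,7,3',4'-tetra-O-benzyltaxifolin (5-OH free).
Conditions: BnBr, Ag2O, CH2Cl2, rt, dark.
Reagents that add atoms: benzyl bromide, BrCc1ccccc1.
Why: neutral silver(I)-assisted benzylation caps the 3-OH without base, so C2 and C3 are not epimerised and the 3-OH cannot compete as a nucleophile in step 4.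

**Step 4**
Reactants: 3 (electrophile, 1 equiv) and 4 (nucleophile, 2 equiv).
Product: 5, protected dimer with the 3→8'' link, (2R,3R)-unit-2 and (2S,3R)-unit-1.
Conditions: Cs2CO3 (1.1 equiv), MeCN, 25 °C, 24 h; then Et3N, 6 h.
Reagents that add atoms: none (Br leaves as bromide).
Why: the ambident chelated 5-phenoxide of 4 alkylates through C8, which is para to O⁻ and ortho to two ring oxygens. This is a Friedel–Crafts-type SN2 C-alkylation with inversion at C3 of 3. Inversion places the aryl where taxifolin's 3-OH was, which is 2,3-trans. The acidic, benzylic C3–H lets any cis epimer equilibrate to trans with Et3N. C2 is not α to the carbonyl and is untouched.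

**Step 5**
Reactants: 5.
Product: 6, target.
Conditions: H2 (1 atm), Pd(OH)2/C, EtOAc/MeOH 1:1, rt, 3 h.
Reagents that add atoms: none (hydrogen only).
Why: hydrogenolysis cleaves all seven benzyl ethers. The ketones, the cyclic C2–O bonds and the stereocenters survive mild, short hydrogenolysis; C3 stays trans by thermodynamic preference.

**Checks performed**
- Configuration: in the target SMILES, unit 2 is (2R,3R), identical to taxifolin. In unit 1, C2 has the same spatial arrangement as taxifolin's C2 and the C3-aryl sits where taxifolin's 3-OH sits. I confirmed both with CIP analysis and SMILES chirality.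
- Atom balance: 3 (C36H29BrO6) + 4 (C43H36O7) − HBr gives 5 (C79H64O13). Removing seven Bn groups gives C30H22O13, the target formula (13 O, 9 OH).
- Functional groups: the ketones and 5-OH survive steps 1–4, and the benzyl ethers survive every step before step 5.
- Stereocenters: C2 and C3 of unit 2, and C2 of unit 1, come from taxifolin. C3 of unit 1 is set in step 4 (inversion, then equilibration to trans), and no later step disturbs it.

**Compound list**
1 | (+)-taxifolin | O=C1c2c(O)cc(O)cc2O[C@H](c2ccc(O)c(O)c2)[C@H]1O | starting material
2 | 7,3',4'-tri-O-benzyltaxifolin | O=C1c2c(O)cc(OCc3ccccc3)cc2O[C@H](c2ccc(OCc3ccccc3)c(OCc3ccccc3)c2)[C@H]1O | intermediate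
3 | (2R,3S)-3-bromo-7,3',4'-tri-O-benzyl-5-hydroxyflavanone | O=C1c2c(O)cc(OCc3ccccc3)cc2O[C@H](c2ccc(OCc3ccccc3)c(OCc3ccccc3)c2)[C@@H]1Br | intermediate
4 | 3,7,3',4'-tetra-O-benzyltaxifolin | O=C1c2c(O)cc(OCc3ccccc3)cc2O[C@H](c2ccc(OCc3ccccc3)c(OCc3ccccc3)c2)[C@H]1OCc1ccccc1 | intermediate
5 | heptabenzyl 3→8'' biflavonoid | O=C1c2c(O)cc(OCc3ccccc3)cc2O[C@H](c2ccc(OCc3ccccc3)c(OCc3ccccc3)c2)[C@H]1c1c(OCc2ccccc2)cc(O)c2c1O[C@H](c1ccc(OCc3ccccc3)c(OCc3ccccc3)c1)[C@@H](OCc1ccccc1)C2=O | intermediate
6 | target (THYM_00006) | O=C1c2c(O)cc(O)cc2O[C@H](c2ccc(O)c(O)c2)[C@H]1c1c(O)cc(O)c2c1O[C@H](c1ccc(O)c(O)c1)[C@@H](O)C2=O | target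

**Totals:** 5 steps in all; longest linear sequence 4 steps (1 → 2 → 3 → 5 → 6), with 4 made in parallel from 2.

**Three steps most likely to fail**
1. **Step 4 (C-alkylation).** O- versus C-alkylation, C6 versus C8 selectivity, or HBr elimination of 3 to the flavone could all compete.
   Fallback: change the bond-forming logic. Use a Pd-catalysed α-arylation of the zinc or silyl enol ether of 7,3',4'-tri-O-benzyl-(S)-eriodictyol with an 8-iodo derivative of 4.
2. **Step 2 (bromination).** The α-bromoketone may eliminate to the flavone or undergo B-ring phenonium rearrangement.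
   Fallback: start the electrophile from (S)-eriodictyol instead, using CuBr2 bromination of its tri-O-benzyl ether, so no C3–O inversion chemistry is needed.
3. **Step 5 (hydrogenolysis).** Aryl-ketone reduction, C2–O hydrogenolysis or incomplete debenzylation are possible.
   Fallback: redo the sequence with protecting groups removable without hydrogenation, such as MOM ethers cleaved with mild acid, or cleave the benzyl ethers with BCl3/pentamethylbenzene at −78 °C.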